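**Plan**

- Ring atoms are numbered as in the target: C1 (C=O), C2 (heptenyl), C3 (CH2OH), C4/C5 (cis-diol), C6 (butenoic acid arm); C1' is the first heptenyl carbon. Enabling feature: the CH2OH oxygen on C3 and C1' on C2 sit 1,4 across C2=C3, so they close to a butenolide (O, CH2, C3, C2, C1'), which is an ester tether between a dienol and propiolic acid; the C4/C5 cis-diol is a masked ring alkene (cyclohexene retron).
- Cuts, in order: C6–C7 (enolate alkylation); C1'=C2' (Julia–Kocienski, which re-closes O–C1' to the lactone); the enone C1=O/C2=C3 back to C1=C2 with H on C3 (singlet-oxygen ene); the diol back to C4=C5; then C1–C6 and C2–C3 together ([4+2]) and the ester C–O.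
- Forward: ester 3; one rhodium-catalysed [4+2] closes the six-membered ring and the lactone; dihydroxylation and acetonide; ene oxidation; lactol; olefination opens the lactone into the CH2OH group and the heptenyl chain; oxidation at C1, alkylation at C6, global deprotection.
- Stereochemistry: C3 (temporary) from the chiral rhodium catalyst; C4/C5 from OsO4 anti to the lactone CH2 on C3; C6 from alkylation anti to O-5; C6' from (R)-hex-5-en-2-ol; both E-alkenes from the Julia–Kocienski step and a stabilised Wittig reaction.

Key step: step 2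

Remark: which antipode of the bisphosphine gives (3aR)-4 has to be assigned in the first run; nothing else in the route depends on that choice.

**Route**

Step 1
Reactants: 1 (2E)-penta-2,4-dien-1-ol; 2 prop-2-ynoic acid
Product: 3 (2E)-penta-2,4-dien-1-yl prop-2-ynoate
Conditions: DCC, DMAP (5 mol %), CH2Cl2, −20 → 0 °C
Reagents that add atoms: none
Why: Steglich esterification at low temperature with only catalytic DMAP should acylate the primary allylic alcohol without conjugate addition to the propiolate or allylic transposition of the dienol.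

Step 2
Reactants: 3 (2E)-penta-2,4-dien-1-yl prop-2-ynoate
Product: 4 (3aR)-3a,6-dihydro-2-benzofuran-1(3H)-one
Conditions: [Rh(cod)2]SbF6 (5 mol %), H8-BINAP (5 mol %, H2-activated; the antipode that gives 3aR), slow addition of 3, CH2Cl2 (0.01 M), 25 °C
Reagents that add atoms: none
Why: Proposed new method: the cationic monovalent rhodium–bisphosphine complex should bind the s-cis diene and the alkyne of 3, undergo oxidative cyclization that joins the inner alkyne carbon to the carbinol-bearing diene terminus (C2–C3, closing the five-membered lactone in the fused, type 1 mode that the three-atom ester tether alone allows) and give an allyl–vinyl rhodacycle of trivalent rhodium, whose reductive elimination joins the alkyne CH to the far diene terminus (C1–C6) and closes the cyclohexa-1,4-diene. The closest known reaction type is the rhodium-catalysed intramolecular [4+2] cycloaddition of tethered 1,3-diene-8-ynes, which is enantioselective with chiral bisphosphines for ether-, sulfonamide- and malonate-tethered substrates and is known without a chiral ligand for ester-tethered ones; the enantioselective use on an ester tether is the untested part. The single new stereocentre C3 (3aR) is set by the ligand, which selects the diene face that is bound during oxidative cyclization. Regiochemistry is fixed by the tether, so the step needs only enantioselectivity and chemoselectivity against alkyne oligomerisation, which high dilution and slow addition should secure. No second stereocentre arises because C6 is unsubstituted.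

Step 3
Reactants: 4 (3aR)-3a,6-dihydro-2-benzofuran-1(3H)-one (crude, used at once under argon)
Product: 5 (3aR,4R,5S)-4,5-dihydroxy-3a,4,5,6-tetrahydro-2-benzofuran-1(3H)-one
Conditions: OsO4 (2 mol %), NMO (1.3 equiv), acetone/H2O (8:1), 0 °C
Reagents that add atoms: osmium tetroxide O=[Os](=O)(=O)=O (oxygen carrier); N-methylmorpholine N-oxide C[N+]1([O-])CCOCC1; water O
Why: Upjohn dihydroxylation should take the isolated cis ring alkene C4=C5 in preference to the ester-conjugated C1=C2 and add both oxygens syn from the face opposite the lactone CH2 on the adjacent C3, so that C4 and C5 are set from C3; the minor facial isomer, which would later lead into the enantiomeric series, is to be removed here by chromatography or crystallisation.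

Step 4
Reactants: 5 diol lactone
Product: 6 acetonide of 5
Conditions: 2,2-dimethoxypropane (3 equiv), PPTS (5 mol %), acetone, 25 °C
Reagents that add atoms: 2,2-dimethoxypropane COC(C)(C)OC
Why: Acid-catalysed transketalisation of the cis-1,2-diol should give the cis-fused dioxolane, which masks both hydroxyls through the oxidative, reductive and basic steps that follow.

Step 5
Reactants: 6 acetonide lactone
Product: 8 7-hydroxy butenolide, via allylic hydroperoxide 7 (not isolated)
Conditions: O2, tetraphenylporphyrin (1 mol %), visible light, CH2Cl2, 0 °C; then PPh3 (1.1 equiv), 0 °C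
Reagents that add atoms: dioxygen O=O
Why: The Schenck ene reaction of singlet oxygen with the α-alkylidene lactone should follow the gem effect of α,β-unsaturated esters, oxygen adding at the β-carbon C1 while the hydrogen on C3 (on the alkyl group geminal to the carbonyl) is removed suprafacially, so that the double bond moves to C2=C3, the C3 stereocentre is erased and PPh3 then reduces the hydroperoxide to the alcohol.

Step 6
Reactants: 8 7-hydroxy butenolide
Product: 9 lactol (both epimers at the hemiacetal carbon)
Conditions: i-Bu2AlH (2.5 equiv), CH2Cl2, −78 °C; aqueous potassium sodium tartrate work-up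
Reagents that add atoms: none
Why: At −78 °C the aluminium lactolate is stable, so reduction of the butenolide carbonyl should stop at the lactol, and the neutral tartrate work-up avoids acid-promoted dehydration to the furan.

Step 7
Reactants: 10 (2R)-hex-5-en-2-ol
Product: 11 tert-butyl[(2R)-hex-5-en-2-yloxy]dimethylsilane
Conditions: TBSCl, imidazole, CH2Cl2, 25 °C
Reagents that add atoms: tert-butyldimethylsilyl chloride CC(C)(C)[Si](C)(C)Cl
Why: Routine silylation protects the carbinol that becomes C6' and leaves the stereocentre untouched.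

Step 8
Reactants: 11 silyl ether
Product: 13 (5R)-5-(tert-butyldimethylsilyloxy)hexan-1-ol, via B-alkyl-9-BBN adduct 12 (not isolated)
Conditions: 9-BBN, THF, 0 → 25 °C; then NaOH, H2O2, 0 °C
Reagents that add atoms: 9-borabicyclo[3.3.1]nonane B1C2CCCC1CCC2 (boron of 12 only); hydrogen peroxide OO
Why: Brown hydroboration–oxidation with the bulky borane should place the hydroxyl at the terminal carbon with anti-Markovnikov selectivity.

Step 9
Reactants: 13 primary alcohol
Product: 14 1-phenyl-1H-tetrazol-5-yl sulfide
Conditions: 1-phenyl-1H-tetrazole-5-thiol, PPh3, DIAD, THF, 0 → 25 °C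
Reagents that add atoms: 1-phenyl-1H-tetrazole-5-thiol Sc1nnnn1-c1ccccc1
Why: The Mitsunobu reaction converts the unhindered primary alcohol into the thioether with the acidic heteroaryl thiol as nucleophile.

Step 10
Reactants: 14 sulfide
Product: 15 1-phenyl-1H-tetrazol-5-yl sulfone
Conditions: (NH4)6Mo7O24·4H2O (10 mol %), 30 % H2O2, EtOH, 0 → 25 °C
Reagents that add atoms: hydrogen peroxide OO
Why: Molybdate-catalysed peroxide oxidation takes the sulfide to the sulfone and is mild enough for the secondary silyl ether.

Step 11
Reactants: 9 lactol; 15 sulfone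
Product: 16 dienyl diol (lactone opened; C1–OH and C3–CH2OH free)
Conditions: KN(SiMe3)2 (3.5 equiv), DME, −60 → 25 °C
Reagents that add atoms: none
Why: In this Julia–Kocienski olefination the metalated sulfone should add to the hydroxy-enal that is in equilibrium with the lactolate under base, and Smiles rearrangement with loss of SO2 and the tetrazolone should give the E-alkene preferentially, which opens the temporary lactone ring, releases the C3 hydroxymethyl group and completes the heptenyl chain in one step.

Step 12
Reactants: 16 dienyl diol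
Product: 17 primary silyl ether
Conditions: TBSCl (1.05 equiv), imidazole, CH2Cl2, 0 °C
Reagents that add atoms: tert-butyldimethylsilyl chloride CC(C)(C)[Si](C)(C)Cl
Why: The primary allylic hydroxyl is silylated much faster than the hindered secondary one at C1, which stays free for oxidation.

Step 13
Reactants: 17 secondary allylic alcohol
Product: 18 cross-conjugated enone
Conditions: Dess–Martin periodinane (1.3 equiv), CH2Cl2, 0 → 25 °C
Reagents that add atoms: none
Why: Dess–Martin oxidation converts the only free hydroxyl into the C1 ketone under conditions that leave the diene, the silyl ethers and the acetonide alone.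

Step 14
Reactants: 19 tert-butyl 2-bromopropanoate
Product: 21 tert-butyl 2-(triphenylphosphoranylidene)propanoate, via phosphonium bromide 20 (not isolated)
Conditions: PPh3, toluene, 80 °C; then NaOH, H2O/CH2Cl2, 25 °C
Reagents that add atoms: triphenylphosphine c1ccc(cc1)P(c1ccccc1)c1ccccc1
Why: SN2 quaternisation of the α-bromo ester followed by deprotonation of the acidic phosphonium salt gives the stabilised ylide.

Step 15
Reactants: 21 ylide; 22 glycolaldehyde dimer
Product: 23 tert-butyl (2E)-4-hydroxy-2-methylbut-2-enoate
Conditions: CH2Cl2, 40 °C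
Reagents that add atoms: none
Why: The Wittig reaction of an α-methyl-substituted stabilised ylide with the monomeric aldehyde released from the dimer should give the E-trisubstituted enoate.

Step 16
Reactants: 23 allylic alcohol
Product: 24 tert-butyl (2E)-4-bromo-2-methylbut-2-enoate
Conditions: CBr4, PPh3, CH2Cl2, 0 °C
Reagents that add atoms: carbon tetrabromide BrC(Br)(Br)Br
Why: The Appel reaction converts the primary allylic alcohol into the bromide under neutral conditions without touching the alkene geometry.

Step 17
Reactants: 18 enone; 24 allylic bromide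
Product: 26 fully protected target, via lithium enolate 25 (not isolated)
Conditions: LiN(SiMe3)2 (1.1 equiv), THF, −78 °C; then 24 (1.5 equiv), DMPU, −78 → −40 °C
Reagents that add atoms: lithium hexamethyldisilazide [Li]N([Si](C)(C)C)[Si](C)(C)C (lithium of 25 only)
Why: Kinetic deprotonation of the enone at the α′ carbon C6 and SN2 alkylation of the cross-conjugated enolate with the reactive allylic bromide should place the side chain on the face opposite the adjacent acetonide oxygen at C5, which sets C6 trans to O-5.

Step 18
Reactants: 26 fully protected target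
Product: 27 pestallic acid O
Conditions: CF3CO2H/CH2Cl2/H2O (10:10:1), 0 → 25 °C
Reagents that add atoms: none
Why: Aqueous trifluoroacetic acid should hydrolyse the acetonide, cleave both silyl ethers and remove the tert-butyl ester by loss of isobutene in one acidic operation, so the β-hydroxy ketone is never exposed to base.

**Compound list**

1 | (2E)-penta-2,4-dien-1-ol | OC/C=C/C=C | starting material
2 | prop-2-ynoic acid (propiolic acid) | C#CC(=O)O | starting material
3 | (2E)-penta-2,4-dien-1-yl prop-2-ynoate | C#CC(=O)OC/C=C/C=C | intermediate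
4 | (3aR)-3a,6-dihydro-2-benzofuran-1(3H)-one (cyclohexa-1,4-diene fused to an α-alkylidene γ-lactone) | O=C1OC[C@@H]2C=CCC=C12 | intermediate
5 | (3aR,4R,5S)-4,5-dihydroxy-3a,4,5,6-tetrahydro-2-benzofuran-1(3H)-one (both OH cis to H-3a, trans to the lactone CH2) | O=C1OC[C@@H]2[C@@H](O)[C@@H](O)CC=C12 | intermediate
6 | (3aR,4R,5S)-4,5-(isopropylidenedioxy)-3a,4,5,6-tetrahydro-2-benzofuran-1(3H)-one (acetonide of 5) | O=C1OC[C@@H]2[C@H]3OC(C)(C)O[C@H]3CC=C12 | intermediate
7 | (4R,5S,7R)-7-hydroperoxy-4,5-(isopropylidenedioxy)-4,5,6,7-tetrahydro-2-benzofuran-1(3H)-one (OOH cis to the acetonide) | O=C1OCC2=C1[C@H](OO)C[C@@H]3OC(C)(C)O[C@H]23 | intermediate (not isolated)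
8 | (4R,5S,7R)-7-hydroxy-4,5-(isopropylidenedioxy)-4,5,6,7-tetrahydro-2-benzofuran-1(3H)-one | O=C1OCC2=C1[C@H](O)C[C@@H]3OC(C)(C)O[C@H]23 | intermediate
9 | (4R,5S,7R)-4,5-(isopropylidenedioxy)-1,3,4,5,6,7-hexahydro-2-benzofuran-1,7-diol (lactol, both C1 epimers) | OC1OCC2=C1[C@H](O)C[C@@H]3OC(C)(C)O[C@H]23 | intermediate
10 | (2R)-hex-5-en-2-ol | C=CCC[C@@H](C)O | starting material
11 | tert-butyl[(2R)-hex-5-en-2-yloxy]dimethylsilane | C=CCC[C@@H](C)O[Si](C)(C)C(C)(C)C | intermediate
12 | 9-[(5R)-5-(tert-butyldimethylsilyloxy)hexyl]-9-borabicyclo[3.3.1]nonane | B1(CCCC[C@@H](C)O[Si](C)(C)C(C)(C)C)C2CCCC1CCC2 | intermediate (not isolated)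
13 | (5R)-5-(tert-butyldimethylsilyloxy)hexan-1-ol | OCCCC[C@@H](C)O[Si](C)(C)C(C)(C)C | intermediate
14 | 5-{[(5R)-5-(tert-butyldimethylsilyloxy)hexyl]sulfanyl}-1-phenyl-1H-tetrazole | c1ccccc1-n1nnnc1SCCCC[C@@H](C)O[Si](C)(C)C(C)(C)C | intermediate
15 | 5-{[(5R)-5-(tert-butyldimethylsilyloxy)hexyl]sulfonyl}-1-phenyl-1H-tetrazole | c1ccccc1-n1nnnc1S(=O)(=O)CCCC[C@@H](C)O[Si](C)(C)C(C)(C)C | intermediate
16 | (1R,4R,5S)-2-[(1E,6R)-6-(tert-butyldimethylsilyloxy)hept-1-en-1-yl]-3-(hydroxymethyl)-4,5-(isopropylidenedioxy)cyclohex-2-en-1-ol | OCC1=C(/C=C/CCC[C@@H](C)O[Si](C)(C)C(C)(C)C)[C@H](O)C[C@@H]2OC(C)(C)O[C@H]12 | intermediate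
17 | (1R,4R,5S)-3-[(tert-butyldimethylsilyloxy)methyl]-2-[(1E,6R)-6-(tert-butyldimethylsilyloxy)hept-1-en-1-yl]-4,5-(isopropylidenedioxy)cyclohex-2-en-1-ol | CC(C)(C)[Si](C)(C)OCC1=C(/C=C/CCC[C@@H](C)O[Si](C)(C)C(C)(C)C)[C@H](O)C[C@@H]2OC(C)(C)O[C@H]12 | intermediate
18 | (4R,5S)-3-[(tert-butyldimethylsilyloxy)methyl]-2-[(1E,6R)-6-(tert-butyldimethylsilyloxy)hept-1-en-1-yl]-4,5-(isopropylidenedioxy)cyclohex-2-en-1-one | CC(C)(C)[Si](C)(C)OCC1=C(/C=C/CCC[C@@H](C)O[Si](C)(C)C(C)(C)C)C(=O)C[C@@H]2OC(C)(C)O[C@H]12 | intermediate
19 | tert-butyl 2-bromopropanoate (racemic) | CC(Br)C(=O)OC(C)(C)C | starting material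
20 | [1-(tert-butoxy)-1-oxopropan-2-yl]triphenylphosphonium bromide | CC(C(=O)OC(C)(C)C)[P+](c1ccccc1)(c1ccccc1)c1ccccc1.[Br-] | intermediate (not isolated)
21 | tert-butyl 2-(triphenylphosphoranylidene)propanoate | CC(=P(c1ccccc1)(c1ccccc1)c1ccccc1)C(=O)OC(C)(C)C | intermediate
22 | glycolaldehyde dimer (1,4-dioxane-2,5-diol; reacts as hydroxyacetaldehyde) | OC1COC(O)CO1 | starting material
23 | tert-butyl (2E)-4-hydroxy-2-methylbut-2-enoate | C/C(=C\CO)C(=O)OC(C)(C)C | intermediate
24 | tert-butyl (2E)-4-bromo-2-methylbut-2-enoate | C/C(=C\CBr)C(=O)OC(C)(C)C | intermediate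
25 | lithium enolate of 18 (O–Li on C1, C1=C6) | CC(C)(C)[Si](C)(C)OCC1=C(/C=C/CCC[C@@H](C)O[Si](C)(C)C(C)(C)C)C(O[Li])=C[C@@H]2OC(C)(C)O[C@H]12 | intermediate (not isolated)
26 | tert-butyl (2E)-4-{(1S,5R,6S)-4-[(tert-butyldimethylsilyloxy)methyl]-3-[(1E,6R)-6-(tert-butyldimethylsilyloxy)hept-1-en-1-yl]-5,6-(isopropylidenedioxy)-2-oxocyclohex-3-en-1-yl}-2-methylbut-2-enoate (side chain trans to the neighbouring acetonide oxygen) | CC(C)(C)[Si](C)(C)OCC1=C(/C=C/CCC[C@@H](C)O[Si](C)(C)C(C)(C)C)C(=O)[C@@H](C/C=C(\C)C(=O)OC(C)(C)C)[C@@H]2OC(C)(C)O[C@H]12 | intermediate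
27 | pestallic acid O, (2E)-4-{(1S,5R,6S)-5,6-dihydroxy-3-[(1E,6R)-6-hydroxyhept-1-en-1-yl]-4-(hydroxymethyl)-2-oxocyclohex-3-en-1-yl}-2-methylbut-2-enoic acid | C/C(=C\C[C@@H]1C(=O)C(/C=C/CCC[C@@H](C)O)=C(CO)[C@@H](O)[C@H]1O)C(=O)O | target

**Step count**

Total: 18 steps. Longest linear sequence: 11 steps (1–6, 11–13, 17, 18).

**Steps most likely to fail**

Step 2 (Proposed new method). The ester carbonyl may bind rhodium and change the rhodacycle geometry so that face discrimination of the diene is poor; the terminal alkynoate may oligomerise at the metal; and the skipped diene may isomerise or aromatise. The fallback uses known chemistry, the copper-catalysed enantioselective Diels–Alder reaction of N-propioloylpyrazoles with dienes, and makes the lactone after the cycloaddition. It sets out from 1 and 2 and comes back at 4. Alcohol 1 is silylated (TBSCl, imidazole) to tert-butyl(dimethyl)[(2E)-penta-2,4-dien-1-yloxy]silane F1. Acid 2 is coupled with 3,5-dimethylpyrazole (DCC) to 1-(3,5-dimethyl-1H-pyrazol-1-yl)prop-2-yn-1-one F2. F1 and F2 are combined with Cu(NTf2)2 (divalent copper) and a chiral 3-(2-naphthyl)alanine amide ligand (whichever enantiomer delivers the 6R adduct); the 1-substituted diene should give the ortho adduct, the acylpyrazole cyclohexa-1,4-diene F3. Desilylation with Bu4NF/AcOH frees the alcohol, which should lactonise onto the acylpyrazole and give 4.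

Step 11. The lactolate may open too slowly, the hindered conjugated aldehyde may give a poor E/Z ratio, and the sulfone anion may decompose before it adds. The fallback builds the alkene by metathesis instead of carbonyl olefination; it sets out from 9 and comes back at 16. Lactol 9 is methylenated with Ph3P=CH2 (from Ph3PCH3Br and KOt-Bu) to the vinyl diol (1R,4R,5S)-2-ethenyl-3-(hydroxymethyl)-4,5-(isopropylidenedioxy)cyclohex-2-en-1-ol F4. Separately, (R)-2-methyloxirane is opened with but-3-enylmagnesium bromide and catalytic CuI to (2R)-hept-6-en-2-ol F5, which is silylated to tert-butyl[(2R)-hept-6-en-2-yloxy]dimethylsilane F6. Cross-metathesis of F4 with excess F6 (second-generation Hoveyda–Grubbs catalyst, RuCl2(H2IMes)(=CH–C6H4-2-O-i-Pr), CH2Cl2, 40 °C) should engage only the terminal vinyl group, since the internal diene alkene is tetrasubstituted, and give 16 with the E-alkene favoured.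

Step 17. The enolate may expel the acetonide oxygen at C5 (β-elimination, then aromatisation); the bromoenoate may react by conjugate addition or at oxygen; and double alkylation or attack on the wrong face is possible. The fallback replaces the basic enolate by a neutral silyl enol ether and a π-allyl electrophile; it sets out from 18 and 23 and comes back at 26. Enone 18 is converted with LiN(SiMe3)2 in the presence of Me3SiCl (in situ quench, −78 °C) into the trimethylsilyl dienol ether F7. Alcohol 23 is converted with ClCO2Me/pyridine into tert-butyl (2E)-4-[(methoxycarbonyl)oxy]-2-methylbut-2-enoate F8. Allylation of F7 with F8 (Pd2(dba)3, dppe, zerovalent palladium, THF, 25 °C) should attack the less substituted allyl terminus, anti to O-5, and give 26.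

**Further compounds**

F1 | step 2 | tert-butyl(dimethyl)[(2E)-penta-2,4-dien-1-yloxy]silane | C=C/C=C/CO[Si](C)(C)C(C)(C)C
F2 | step 2 | 1-(3,5-dimethyl-1H-pyrazol-1-yl)prop-2-yn-1-one | C#CC(=O)n1nc(C)cc1C
F3 | step 2 | [(6R)-6-{[tert-butyl(dimethyl)silyl]oxymethyl}cyclohexa-1,4-dien-1-yl](3,5-dimethyl-1H-pyrazol-1-yl)methanone | Cc1cc(C)n(n1)C(=O)C1=CCC=C[C@H]1CO[Si](C)(C)C(C)(C)C
F4 | step 11 | (1R,4R,5S)-2-ethenyl-3-(hydroxymethyl)-4,5-(isopropylidenedioxy)cyclohex-2-en-1-ol | OCC1=C(C=C)[C@H](O)C[C@@H]2OC(C)(C)O[C@H]12
F5 | step 11 | (2R)-hept-6-en-2-ol | C=CCCC[C@@H](C)O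
F6 | step 11 | tert-butyl[(2R)-hept-6-en-2-yloxy]dimethylsilane | C=CCCC[C@@H](C)O[Si](C)(C)C(C)(C)C
F7 | step 17 | trimethylsilyl dienol ether of 18 (Me3SiO on C1, C1=C6) | CC(C)(C)[Si](C)(C)OCC1=C(/C=C/CCC[C@@H](C)O[Si](C)(C)C(C)(C)C)C(O[Si](C)(C)C)=C[C@@H]2OC(C)(C)O[C@H]12
F8 | step 17 | tert-butyl (2E)-4-[(methoxycarbonyl)oxy]-2-methylbut-2-enoate | C/C(=C\COC(=O)OC)C(=O)OC(C)(C)C
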